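The fully substituted quinone ring carries the pattern C(indolyl)–C(O)–C(O) twice. The route cuts it into two halves. The two-carbon unit is the quinone carbonyl carbon beside the hydroxy-bearing carbon plus its indolyl-bearing neighbour, made as a 3-indolyl siloxyalkyne. The four-carbon unit is a squarate-derived 2-tert-butoxy-3-indolyl-4-siloxycyclobutenone. A Danheiser benzannulation joins them in one thermal operation. It forms the C(OH)–C(=O) bond and the bond from the second indolyl-bearing carbon to the carbon that will carry the hydroperoxy group, giving the hexasubstituted ring with every oxygen differentiated. Desilylation with air oxidation, O-methylation, tert-butyl cleavage and perhydrolysis finish the synthesis.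

Key step: step 8

Remark: Ar = 5-(3-methylbut-2-en-1-yl)-1-(triisopropylsilyl)indol-3-yl and Ar' = 5-(3-methylbut-2-en-1-yl)-1H-indol-3-yl. Hydroxy- and hydroperoxyquinones are drawn as 1,4-benzoquinone tautomers. The ring stereocentres of 7, 8, 10, 11, 17 and 19 are racemic and vanish on aromatisation; the target is achiral.

Step 1
Reactants: 1 5-bromo-1H-indole; 2 tributyl(3-methylbut-2-en-1-yl)stannane
Product: 3 5-(3-methylbut-2-en-1-yl)-1H-indole
Conditions: Pd(PPh3)4 (5 mol %), DMF, 100 °C
Reagents that add atoms: none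
Why: Stille cross-coupling of the aryl bromide with the prenylstannane should deliver the linear prenyl group by reductive elimination at the unhindered CH2 terminus and tolerates the free N–H.

Step 2
Reactants: 3 5-(3-methylbut-2-en-1-yl)-1H-indole
Product: 5 3-bromo-5-(3-methylbut-2-en-1-yl)-1-(triisopropylsilyl)indole, via N-silylindole 4 (not isolated)
Conditions: n-BuLi, THF, −78 °C; i-Pr3SiCl, −78 → 0 °C; then NBS, −78 °C
Reagents that add atoms: triisopropylsilyl chloride CC(C)[Si](Cl)(C(C)C)C(C)C; N-bromosuccinimide O=C1CCC(=O)N1Br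
Why: One-pot N-silylation and electrophilic aromatic bromination, in which NBS should attack C3 of the N-silylindole at −78 °C faster than the trisubstituted alkene.

Step 3
Reactants: 6 di-tert-butyl squarate (3,4-di-tert-butoxycyclobut-3-ene-1,2-dione)
Product: 7 2,3-di-tert-butoxy-4-hydroxycyclobut-2-en-1-one (racemic)
Conditions: LiAlH(OtBu)3, THF, −78 → −20 °C; aq. NH4Cl
Reagents that add atoms: none
Why: Chemoselective metal hydride 1,2-reduction, in which the bulky LiAlH(OtBu)3 should reduce one of the two equivalent vinylogous ester carbonyls and stop at the monoalcohol.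

Step 4
Reactants: 7 2,3-di-tert-butoxy-4-hydroxycyclobut-2-en-1-one
Product: 8 2,3-di-tert-butoxy-4-[(tert-butyldimethylsilyl)oxy]cyclobut-2-en-1-one (racemic)
Conditions: t-BuMe2SiCl, imidazole, DMF, 0 → 25 °C
Reagents that add atoms: tert-butyldimethylsilyl chloride CC(C)(C)[Si](C)(C)Cl
Why: Silyl ether formation at the secondary alcohol under neutral conditions, which blocks the hydroxyl that would otherwise lactonise the later vinylketene.

Step 5
Reactants: 5 3-bromo-5-(3-methylbut-2-en-1-yl)-1-(triisopropylsilyl)indole; 8 2,3-di-tert-butoxy-4-[(tert-butyldimethylsilyl)oxy]cyclobut-2-en-1-one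
Product: 11 2-tert-butoxy-4-[(tert-butyldimethylsilyl)oxy]-3-Ar-cyclobut-2-en-1-one (racemic), via 3-lithioindole 9 (not isolated), via lithium alkoxide 10 (not isolated)
Conditions: 5, t-BuLi (2 equiv), THF, −78 °C; add 8; then (CF3CO)2O, −78 → 0 °C; aq. NaHCO3
Reagents that add atoms: none
Why: Bromine–lithium exchange, 1,2-addition of the aryllithium to the vinylogous ester carbonyl and anhydride-induced ionisation with loss of the tert-butyl group from the distal alkoxy oxygen amount to a Stork–Danheiser-type 1,3-carbonyl transposition, which should place the indole on the β-carbon and leave the tert-butoxy group on the α-carbon.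

Step 6
Reactants: 5 3-bromo-5-(3-methylbut-2-en-1-yl)-1-(triisopropylsilyl)indole
Product: 12 ethyl 5-(3-methylbut-2-en-1-yl)-1-(triisopropylsilyl)indole-3-carboxylate
Conditions: Pd(OAc)2 (3 mol %), Xantphos (6 mol %), CO (1 atm), EtOH (10 equiv), Et3N (3 equiv), toluene, 80 °C
Reagents that add atoms: carbon monoxide [C-]#[O+]; ethanol CCO
Why: Palladium-catalysed alkoxycarbonylation of an aryl bromide, in which oxidative addition to the zerovalent palladium–Xantphos complex, CO insertion and ethanolysis of the acylpalladium bromide should give the ester under weakly basic conditions that leave the N–Si bond and the prenyl alkene untouched.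

Step 7
Reactants: 12 ethyl 5-(3-methylbut-2-en-1-yl)-1-(triisopropylsilyl)indole-3-carboxylate
Product: 15 5-(3-methylbut-2-en-1-yl)-1-(triisopropylsilyl)-3-{[(triisopropylsilyl)oxy]ethynyl}indole, via dibromoketone enolate 13 (not isolated), via lithium ynolate 14 (not isolated)
Conditions: CH2Br2, lithium 2,2,6,6-tetramethylpiperidide (LiTMP), THF, −78 °C; add 12; LiN(SiMe3)2; n-BuLi, −78 → 25 °C; i-Pr3SiCl, −78 → 25 °C
Reagents that add atoms: dibromomethane BrCBr; triisopropylsilyl chloride CC(C)[Si](Cl)(C(C)C)C(C)C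
Why: Kowalski ester homologation, in which LiCHBr2 adds to the ester, the dibromoketone enolate undergoes bromine–lithium exchange and 1,2-aryl shift to the ynolate, and the bulky silyl chloride should silylate it on oxygen.

Step 8
Reactants: 11 2-tert-butoxy-4-[(tert-butyldimethylsilyl)oxy]-3-Ar-cyclobut-2-en-1-one; 15 5-(3-methylbut-2-en-1-yl)-1-(triisopropylsilyl)-3-{[(triisopropylsilyl)oxy]ethynyl}indole
Product: 20 4-tert-butoxy-6-[(tert-butyldimethylsilyl)oxy]-3-[(triisopropylsilyl)oxy]-2,5-bis(Ar)phenol, via vinylketene 16 (not isolated), via vinylcyclobutenone 17 (not isolated), via dienylketene 18 (not isolated), via cyclohexadienone 19 (not isolated)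
Conditions: 11 (1.3 equiv), toluene (0.2 M), argon, sealed tube, 80 °C, then 110 °C
Reagents that add atoms: none
Why: Danheiser benzannulation: thermal 4π electrocyclic opening of 11 with outward rotation of the siloxy group gives alkoxy(vinyl)ketene 16, which should undergo a regioselective [2+2] cycloaddition with 15, the indolyl-bearing alkyne carbon bonding to the ketene carbonyl carbon and the siloxy-bearing carbon to the tert-butoxy-bearing carbon, so that both new ring bonds are made in 17. 4π opening of 17, with the tert-butoxy group rotating outward, gives the (Z)-dienylketene 18, and the six-membered ring closes by a thermal disrotatory 6π electrocyclisation that rejoins the ketene carbon to the CH(OSi) terminus (the two carbons that were bonded in 11); enolisation of cyclohexadienone 19 gives phenol 20. The closest known reaction type is the benzannulation of cyclobutenones with trialkylsiloxyalkynes to give resorcinol monosilyl ethers. No stereocentre survives, because the racemic CH(OSi) centre of 11 and 19 is lost on aromatisation. The step needs head-to-tail regiochemistry in the ketene–alkyne cycloaddition, secured by the polarisation of the siloxyalkyne (the oxygen lone pair makes the β-carbon nucleophilic), which places the two indoles para and the free phenol on the carbon bonded to the incoming indolyl carbon. It also needs intermolecular capture of 16 to outrun lactonisation and dimerisation, secured by the silyl ether on the ring oxygen and by the electron-rich alkyne.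

Step 9
Reactants: 20 4-tert-butoxy-6-[(tert-butyldimethylsilyl)oxy]-3-[(triisopropylsilyl)oxy]-2,5-bis(Ar)phenol
Product: 22 2-tert-butoxy-5-hydroxy-3,6-bis(Ar')-1,4-benzoquinone, via hydroxyhydroquinone 21 (not isolated)
Conditions: Bu4NF (6 equiv), THF, argon, 0 → 25 °C; then air, 25 °C; aq. NH4Cl
Reagents that add atoms: none
Why: Fluoride desilylation of the two N–Si and two O–Si bonds followed by autoxidation of the resulting benzene-1,2,4-triol should give the hydroxyquinone, the aryl tert-butyl ether being inert to both.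

Step 10
Reactants: 22 2-tert-butoxy-5-hydroxy-3,6-bis(Ar')-1,4-benzoquinone
Product: 23 2-tert-butoxy-5-methoxy-3,6-bis(Ar')-1,4-benzoquinone
Conditions: Me3SiCHN2, MeOH–toluene (1:4), 0 °C
Reagents that add atoms: (trimethylsilyl)diazomethane C[Si](C)(C)C=[N+]=[N-]
Why: Diazoalkane O-methylation of the vinylogous carboxylic acid should give the more stable 2,5-dialkoxy-1,4-quinone and leave the indole N–H groups untouched.

Step 11
Reactants: 23 2-tert-butoxy-5-methoxy-3,6-bis(Ar')-1,4-benzoquinone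
Product: 24 2-hydroxy-5-methoxy-3,6-bis(Ar')-1,4-benzoquinone
Conditions: CF3CO2H (10 equiv), CH2Cl2, 0 °C, short reaction time
Reagents that add atoms: none
Why: Acidolysis of the vinylogous tert-butyl ester (E1 loss of the tert-butyl cation as isobutene) should free the hydroxyl, while the methyl ether is inert and the prenyl groups are spared by the short exposure at 0 °C.

Step 12
Reactants: 24 2-hydroxy-5-methoxy-3,6-bis(Ar')-1,4-benzoquinone
Product: 25 hydroperoxycochliodinol (2-hydroperoxy-5-hydroxy-3,6-bis(Ar')-1,4-benzoquinone)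
Conditions: 30% aq. H2O2 (1.5 equiv), LiOH (2.2 equiv), THF–H2O, −10 → 0 °C, dark; then cold 1 M HCl to pH 3
Reagents that add atoms: hydrogen peroxide OO
Why: Perhydrolysis of a vinylogous ester by addition–elimination of the hydroperoxide anion at the methoxy-bearing quinone carbon, as in peracid formation from activated esters and in hydroperoxide substitution on halogenated quinones; HOO− is far more nucleophilic than HO−, and the product is kept as its non-oxidising anion until cold acidification.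

Compound list
1 | 5-bromo-1H-indole | Brc1ccc2[nH]ccc2c1 | starting material
2 | tributyl(3-methylbut-2-en-1-yl)stannane | CCCC[Sn](CCCC)(CCCC)CC=C(C)C | starting material
3 | 5-(3-methylbut-2-en-1-yl)-1H-indole | CC(C)=CCc1ccc2[nH]ccc2c1 | intermediate
4 | 5-(3-methylbut-2-en-1-yl)-1-(triisopropylsilyl)indole (not isolated) | CC(C)=CCc1ccc2c(ccn2[Si](C(C)C)(C(C)C)C(C)C)c1 | intermediate
5 | 3-bromo-5-(3-methylbut-2-en-1-yl)-1-(triisopropylsilyl)indole | CC(C)=CCc1ccc2c(c1)c(Br)cn2[Si](C(C)C)(C(C)C)C(C)C | intermediate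
6 | di-tert-butyl squarate | CC(C)(C)OC1=C(OC(C)(C)C)C(=O)C1=O | starting material
7 | 2,3-di-tert-butoxy-4-hydroxycyclobut-2-en-1-one (racemic) | CC(C)(C)OC1=C(OC(C)(C)C)C(=O)C1O | intermediate
8 | 2,3-di-tert-butoxy-4-[(tert-butyldimethylsilyl)oxy]cyclobut-2-en-1-one (racemic) | CC(C)(C)OC1=C(OC(C)(C)C)C(=O)C1O[Si](C)(C)C(C)(C)C | intermediate
9 | 3-lithio-5-(3-methylbut-2-en-1-yl)-1-(triisopropylsilyl)indole (not isolated) | [Li]c1cn([Si](C(C)C)(C(C)C)C(C)C)c2ccc(CC=C(C)C)cc12 | intermediate
10 | lithium 1-Ar-2,3-di-tert-butoxy-4-[(tert-butyldimethylsilyl)oxy]cyclobut-2-en-1-olate (diastereomer mixture, not isolated) | [Li+].[O-]C1(c2cn([Si](C(C)C)(C(C)C)C(C)C)c3ccc(CC=C(C)C)cc23)C(OC(C)(C)C)=C(OC(C)(C)C)C1O[Si](C)(C)C(C)(C)C | intermediate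
11 | 2-tert-butoxy-4-[(tert-butyldimethylsilyl)oxy]-3-Ar-cyclobut-2-en-1-one (racemic) | O=C1C(OC(C)(C)C)=C(c2cn([Si](C(C)C)(C(C)C)C(C)C)c3ccc(CC=C(C)C)cc23)C1O[Si](C)(C)C(C)(C)C | intermediate
12 | ethyl 5-(3-methylbut-2-en-1-yl)-1-(triisopropylsilyl)indole-3-carboxylate | CCOC(=O)c1cn([Si](C(C)C)(C(C)C)C(C)C)c2ccc(CC=C(C)C)cc12 | intermediate
13 | lithium 1-Ar-2,2-dibromoethen-1-olate (not isolated) | [Li+].[O-]C(=C(Br)Br)c1cn([Si](C(C)C)(C(C)C)C(C)C)c2ccc(CC=C(C)C)cc12 | intermediate
14 | lithium 2-Ar-ethyn-1-olate (not isolated) | [Li+].[O-]C#Cc1cn([Si](C(C)C)(C(C)C)C(C)C)c2ccc(CC=C(C)C)cc12 | intermediate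
15 | Ar–C≡C–OSi(i-Pr)3, 5-(3-methylbut-2-en-1-yl)-1-(triisopropylsilyl)-3-{[(triisopropylsilyl)oxy]ethynyl}indole | CC(C)[Si](OC#Cc1cn([Si](C(C)C)(C(C)C)C(C)C)c2ccc(CC=C(C)C)cc12)(C(C)C)C(C)C | intermediate
16 | (E)-2-tert-butoxy-3-Ar-4-[(tert-butyldimethylsilyl)oxy]buta-1,3-dien-1-one (not isolated) | O=C=C(OC(C)(C)C)/C(c1cn([Si](C(C)C)(C(C)C)C(C)C)c2ccc(CC=C(C)C)cc12)=C/O[Si](C)(C)C(C)(C)C | intermediate
17 | 4-tert-butoxy-2-Ar-3-[(triisopropylsilyl)oxy]-4-{(E)-1-Ar-2-[(tert-butyldimethylsilyl)oxy]vinyl}cyclobut-2-en-1-one (racemic, not isolated) | O=C1C(c2cn([Si](C(C)C)(C(C)C)C(C)C)c3ccc(CC=C(C)C)cc23)=C(O[Si](C(C)C)(C(C)C)C(C)C)C1(OC(C)(C)C)/C(c2cn([Si](C(C)C)(C(C)C)C(C)C)c3ccc(CC=C(C)C)cc23)=C/O[Si](C)(C)C(C)(C)C | intermediate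
18 | (3Z,5E)-4-tert-butoxy-2,5-bis(Ar)-6-[(tert-butyldimethylsilyl)oxy]-3-[(triisopropylsilyl)oxy]hexa-1,3,5-trien-1-one (not isolated) | O=C=C(c1cn([Si](C(C)C)(C(C)C)C(C)C)c2ccc(CC=C(C)C)cc12)/C(O[Si](C(C)C)(C(C)C)C(C)C)=C(OC(C)(C)C)\C(c1cn([Si](C(C)C)(C(C)C)C(C)C)c2ccc(CC=C(C)C)cc12)=C\O[Si](C)(C)C(C)(C)C | intermediate
19 | 4-tert-butoxy-6-[(tert-butyldimethylsilyl)oxy]-2,5-bis(Ar)-3-[(triisopropylsilyl)oxy]cyclohexa-2,4-dien-1-one (racemic, not isolated) | O=C1C(c2cn([Si](C(C)C)(C(C)C)C(C)C)c3ccc(CC=C(C)C)cc23)=C(O[Si](C(C)C)(C(C)C)C(C)C)C(OC(C)(C)C)=C(c2cn([Si](C(C)C)(C(C)C)C(C)C)c3ccc(CC=C(C)C)cc23)C1O[Si](C)(C)C(C)(C)C | intermediate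
20 | 4-tert-butoxy-6-[(tert-butyldimethylsilyl)oxy]-3-[(triisopropylsilyl)oxy]-2,5-bis(Ar)phenol | Oc1c(-c2cn([Si](C(C)C)(C(C)C)C(C)C)c3ccc(CC=C(C)C)cc23)c(O[Si](C(C)C)(C(C)C)C(C)C)c(OC(C)(C)C)c(-c2cn([Si](C(C)C)(C(C)C)C(C)C)c3ccc(CC=C(C)C)cc23)c1O[Si](C)(C)C(C)(C)C | intermediate
21 | 5-tert-butoxy-3,6-bis(Ar')benzene-1,2,4-triol (not isolated) | Oc1c(-c2c[nH]c3ccc(CC=C(C)C)cc23)c(O)c(OC(C)(C)C)c(-c2c[nH]c3ccc(CC=C(C)C)cc23)c1O | intermediate
22 | 2-tert-butoxy-5-hydroxy-3,6-bis(Ar')-1,4-benzoquinone | OC1=C(c2c[nH]c3ccc(CC=C(C)C)cc23)C(=O)C(OC(C)(C)C)=C(c2c[nH]c3ccc(CC=C(C)C)cc23)C1=O | intermediate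
23 | 2-tert-butoxy-5-methoxy-3,6-bis(Ar')-1,4-benzoquinone | COC1=C(c2c[nH]c3ccc(CC=C(C)C)cc23)C(=O)C(OC(C)(C)C)=C(c2c[nH]c3ccc(CC=C(C)C)cc23)C1=O | intermediate
24 | 2-hydroxy-5-methoxy-3,6-bis(Ar')-1,4-benzoquinone | COC1=C(c2c[nH]c3ccc(CC=C(C)C)cc23)C(=O)C(O)=C(c2c[nH]c3ccc(CC=C(C)C)cc23)C1=O | intermediate
25 | hydroperoxycochliodinol | CC(C)=CCc1ccc2[nH]cc(C3=C(O)C(=O)C(c4c[nH]c5ccc(CC=C(C)C)cc45)=C(OO)C3=O)c2c1 | target

Total steps: 12. Longest linear sequence: 9 steps (1, 2, 6, 7, 8, 9, 10, 11, 12).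

Steps most likely to fail

Step 8. The crowded alkoxy(vinyl)ketene may dimerise or acylate the product phenol faster than the hindered aryl siloxyalkyne traps it. The electron-donating N-silylindolyl group may also erode the regiochemistry of the ketene–alkyne cycloaddition. The fallback gives up ring construction and substitutes a preformed quinone. It sets out from 3: two equivalents of 3 are condensed with tetrabromo-1,4-benzoquinone (bromanil) and Cs2CO3 in MeCN to give 2,5-dibromo-3,6-bis(Ar')-1,4-benzoquinone F1. NaOMe in MeOH exchanges both vinylic bromides to give 2,5-dimethoxy-3,6-bis(Ar')-1,4-benzoquinone F2. One equivalent of NaOH in aqueous THF hydrolyses a single vinylogous ester, because the resulting monoanion resists a second attack, and the sequence comes back to the route at 24.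

Step 12. The hydroperoxide anion may add to a quinone carbonyl and cleave the ring, or excess HOO− may reduce the product hydroperoxide with loss of O2 back to the dihydroxyquinone. The fallback sets out from 24 and uses a monoprotected hydrogen peroxide. 2-Hydroperoxy-2-methoxypropane F3, made by ozonolysis of 2,3-dimethylbut-2-ene in methanol, is deprotonated with KOtBu in THF at 0 °C and displaces the methoxy group to give 2-hydroxy-5-[(2-methoxypropan-2-yl)peroxy]-3,6-bis(Ar')-1,4-benzoquinone F4. Brief treatment with AcOH–THF–H2O at 25 °C hydrolyses the peroxy ketal and comes back to the route at 25.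

Step 7. LiCHBr2 may add only sluggishly to the hindered, electron-rich indole-3-carboxylate (a vinylogous carbamate), or the ynolate may be silylated on carbon instead of oxygen. The fallback sets out from 5 and makes the ynolate by oxidation of an acetylide. Bromine–lithium exchange of 5 (t-BuLi, THF, −78 °C), as in step 5, and quenching with DMF give 5-(3-methylbut-2-en-1-yl)-1-(triisopropylsilyl)indole-3-carbaldehyde F5. Ohira–Bestmann homologation (dimethyl (1-diazo-2-oxopropyl)phosphonate, K2CO3, MeOH) gives 3-ethynyl-5-(3-methylbut-2-en-1-yl)-1-(triisopropylsilyl)indole F6. Its lithium acetylide (n-BuLi, THF, −78 °C) is oxidised with lithium tert-butyl peroxide (from t-BuOOH and LiN(SiMe3)2) to the ynolate, which is trapped with i-Pr3SiOTf, and the sequence comes back to the route at 15.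

Further compounds
F1 | step 8 | 2,5-dibromo-3,6-bis[5-(3-methylbut-2-en-1-yl)-1H-indol-3-yl]-1,4-benzoquinone | BrC1=C(c2c[nH]c3ccc(CC=C(C)C)cc23)C(=O)C(Br)=C(c2c[nH]c3ccc(CC=C(C)C)cc23)C1=O
F2 | step 8 | 2,5-dimethoxy-3,6-bis[5-(3-methylbut-2-en-1-yl)-1H-indol-3-yl]-1,4-benzoquinone | COC1=C(c2c[nH]c3ccc(CC=C(C)C)cc23)C(=O)C(OC)=C(c2c[nH]c3ccc(CC=C(C)C)cc23)C1=O
F3 | step 12 | 2-hydroperoxy-2-methoxypropane | COC(C)(C)OO
F4 | step 12 | 2-hydroxy-5-[(2-methoxypropan-2-yl)peroxy]-3,6-bis[5-(3-methylbut-2-en-1-yl)-1H-indol-3-yl]-1,4-benzoquinone | COC(C)(C)OOC1=C(c2c[nH]c3ccc(CC=C(C)C)cc23)C(=O)C(O)=C(c2c[nH]c3ccc(CC=C(C)C)cc23)C1=O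
F5 | step 7 | 5-(3-methylbut-2-en-1-yl)-1-(triisopropylsilyl)indole-3-carbaldehyde | O=Cc1cn([Si](C(C)C)(C(C)C)C(C)C)c2ccc(CC=C(C)C)cc12
F6 | step 7 | 3-ethynyl-5-(3-methylbut-2-en-1-yl)-1-(triisopropylsilyl)indole | C#Cc1cn([Si](C(C)C)(C(C)C)C(C)C)c2ccc(CC=C(C)C)cc12
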